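Readings and results are simulated with made-up constants; noise was put on by code.

The ratio [free monomer]/[monomer in chains] is what Ana and Ben dispute for the spring flask, which is followed so far in the readings below.

all flasks: pre-initiator 4 mol%
- spring: free monomer 0.010 M (fed, over 2.5 d); the very flask that is asked about, followed so far
- dawn: free monomer 0.020 M (fed, over 2.5 d); run made earlier
- flask: free monomer 0.010 M (fed, over 2.5 d); time 10 d

spring run (percent of the free monomer charged)

| time / h | monomer in chains / % | free monomer / % |
|---|---|---|
| 4.00 | 0 | 5.9 |
| 8.00 | 0.3 | 12.8 |
| 12.0 | 1.3 | 18.5 |
| 15.0 | 2.1 | 22.7 |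
| 20.0 | 4.9 | 28.5 |

dawn run (percent of the free monomer charged)

| time / d | monomer in chains / % | free monomer / % |
|---|---|---|
| 2.08 | 45.8 | 26.6 |
| 4.00 | 55.5 | 2.2 |
| 6.00 | 32.6 | 0 |
| 8.00 | 18.5 | 0 |
| 10.0 | 10.3 | 0.2 |

(readings scatter by 0.3 percentage points)

- the best time, 10 d at the latest, for monomer in chains
- the amount of monomer in chains, in percent of the free monomer charged, at that time

- percentages count the whole charge, also what has not yet gone in

Ben holds that chains grow until free monomer is used up. The dawn run has 2.2 % free monomer left at 4.00 d, which is 1.50 d after its feed ended. The spring flask has half the concentration, so he takes uptake to be half as fast, doubles that interval and expects the best time near 5.50 d.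

Ana holds that chains are lost throughout, so they stop growing when uptake, k[free monomer], equals loss, kd[monomer in chains]. Here k is a pseudo-first-order constant. Dividing one rate by the other removes time. Late dawn chains fall from 32.6 % to 10.3 % between 6.00 d and 10.0 d, so Ana reads kd from these readings as 0.288 d⁻¹. Ana treats dawn free monomer as nearly stationary under the feed. The whole charge over 2.5 d, divided by the 26.6 % standing at 2.08 d, then gives k as 1.50 d⁻¹. Taking k in proportion to charge, Ana gives the spring flask 0.752 d⁻¹. That gives 0.383 for the crossing ratio, the value of [free monomer]/[monomer in chains] at which uptake equals loss.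

The forecast sides with Ana, from “chains decaying first-order to something other than monomer”: 3.6 d and 53 %. Its uptake constant for the spring flask is about 0.035 per hour, where Ana's reckoning gives 0.0313 h⁻¹.

The simulation gives 3.59 d and 54.3 %, and the ratio there is 0.343, against Ana's 0.383. At 5.00 d the spring flask is down to 46.4 %, so Ben loses.

    pre-initiator → initiator (k = 0.0526 h⁻¹)
    free monomer + initiator → living end + monomer in chains (k = 88.8 L mol⁻¹ h⁻¹)
    free monomer + living end → monomer in chains + living end, rate k3*[living end]*[free monomer] (k = 88.5 L mol⁻¹ h⁻¹)
    monomer in chains → over-reaction product (k = 0.0120 h⁻¹)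

A run without the passing of monomer in chains into over-reaction product climbs to 99.9 % against 54.3 %. That is Ben's region, a crossing ratio of zero.

In the neighbour flask with 1.6 mol% of pre-initiator, taking k in proportion to loading, the reckoned crossing ratio rises to 0.958, so the reckoning has chains turn there with [free monomer] near [monomer in chains]. The computed best there is 38.9 %.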